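**Retrosynthetic overview**

1. Side chain last: C12–C13 by Suzuki coupling of a C12 alkenyl boronate with 3-bromofuran-2(5H)-one; the boronate by cross-metathesis of the C9 vinyl group (C11=C12); C8=C17 from a C8 ketone masked as a dioxolane.
2. Ring A groups (3α-OH, C4 methyl and CH2OAc, 5β-H) from a 3-oxo-4-carbomethoxy-1,4-dienone by conjugate reduction, reductive methylation, hydride reduction and monoacetylation.
3. Key disconnection C9–C10 (ring B): the C3 oxygen, the carboxyl-level C19 on C4 and the C10 methyl, para to C3–O and ortho to the C5 tether, are the pattern of a 6-alkyl-5-methylsalicylate; its phenoxide para carbon is quaternized by a tethered C9–C11–C12 allyl unit, which leaves C11=C12 as a vinyl branch.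
4. The tether (C6–C7–C8 ketal–allylic carbonate) is built on methyl 5,6-dimethylsalicylate by lateral lithiation/allylation, alkene cleavage, alkenylzinc addition, oxidation and ketalization; the salicylate comes from methyl acetoacetate and tiglic aldehyde.
5. Ring order: ring A first (as the arene), ring B in the key step, the butenolide ring brought in intact at the end.

Key step: step 12

Remark (numbering): labdane positions are used for all bicyclic intermediates (C17 = C8 methylene carbon, C18 = C4 methyl, C19 = C4 carboxyl/CH2O carbon, C20 = C10 methyl); α is the face of the C10 methyl group.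
Remark (assumption): in step 12 the closure is taken to run through the arrangement with C9–H over the ring, which places vinyl and C10 methyl cis, and the phosphoramidite antipode is the one whose usual sense of induction gives the C9 configuration drawn.

**Route**

Step 1
Reactants: 1 methyl acetoacetate; 2 (E)-2-methylbut-2-enal
Product: 3 methyl 5,6-dimethyl-2-oxocyclohex-3-ene-1-carboxylate (mixture of diastereomers)
Conditions: NaOMe (0.2 equiv), MeOH, 0 °C to reflux
Reagents that add atoms: none
Why: Base-catalysed Michael addition of the acetoacetate to the enal and intramolecular aldol condensation (Robinson-type annulation) should place the two methyl groups on adjacent ring carbons next to the ester-bearing carbon; the stereocentres formed are erased in step 2.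

Step 2
Reactants: 3 methyl 5,6-dimethyl-2-oxocyclohex-3-ene-1-carboxylate
Product: 4 methyl 2-hydroxy-5,6-dimethylbenzoate
Conditions: DDQ (1.1 equiv), toluene, 100 °C
Reagents that add atoms: none
Why: DDQ dehydrogenation of the enolizable cyclohexenone β-keto ester should give its aromatic tautomer, the 5,6-dimethylsalicylate, with the substitution pattern fixed by step 1.

Step 3
Reactants: 4 methyl 2-hydroxy-5,6-dimethylbenzoate
Product: 5 methyl 2-[(4-methoxybenzyl)oxy]-5,6-dimethylbenzoate
Conditions: PMBCl, K2CO3, NaI (cat.), DMF, 60 °C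
Reagents that add atoms: 4-methoxybenzyl chloride, COc1ccc(CCl)cc1
Why: Williamson etherification of the hydrogen-bonded phenol; the PMB ether tolerates LDA and is removed later by oxidation, without acid.

Step 4
Reactants: 5 methyl 2-[(4-methoxybenzyl)oxy]-5,6-dimethylbenzoate; 6 allyl bromide
Product: 8 methyl 6-(but-3-en-1-yl)-2-[(4-methoxybenzyl)oxy]-5-methylbenzoate, via benzylic lithium 7 (not isolated)
Conditions: LDA (1.1 equiv), THF, −78 °C; then 6, −78 to −20 °C
Reagents that add atoms: none
Why: Lateral lithiation: only the methyl ortho to the ester gives an ester-stabilized (extended enolate) benzylic anion, which should be alkylated by allyl bromide (SN2).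

Step 5
Reactants: 8 methyl 6-(but-3-en-1-yl)-2-[(4-methoxybenzyl)oxy]-5-methylbenzoate
Product: 10 methyl 2-[(4-methoxybenzyl)oxy]-5-methyl-6-(3-oxopropyl)benzoate, via vicinal diol 9 (not isolated)
Conditions: OsO4 (2 mol%), NaIO4 (3 equiv), 2,6-lutidine, dioxane/H2O, rt
Reagents that add atoms: osmium tetroxide, O=[Os](=O)(=O)=O; sodium periodate, [Na+].[O-]I(=O)(=O)=O
Why: Lemieux–Johnson dihydroxylation/glycol cleavage of the terminal alkene gives the C8 aldehyde and spares the electron-rich PMB arene, which ozone could attack.

Step 6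
Reactants: 10 methyl 2-[(4-methoxybenzyl)oxy]-5-methyl-6-(3-oxopropyl)benzoate; 11 tert-butyldimethyl(prop-2-yn-1-yloxy)silane
Product: 14 methyl 6-[(E)-6-(tert-butyldimethylsilyloxy)-3-hydroxyhex-4-en-1-yl]-2-[(4-methoxybenzyl)oxy]-5-methylbenzoate (racemic carbinol), via alkenylzirconocene 12 (not isolated), via alkenylzinc 13 (not isolated)
Conditions: 11, Cp2Zr(H)Cl, CH2Cl2, rt; Me2Zn, −65 °C; then 10, 0 °C
Reagents that add atoms: none
Why: Hydrozirconation of the terminal alkyne gives the (E)-alkenyl metal, and after transmetalation to zinc it should add to the aldehyde only (1,2-addition), the hindered aryl ester being inert; the racemic carbinol centre is removed in step 7.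

Step 7
Reactants: 14 methyl 6-[(E)-6-(tert-butyldimethylsilyloxy)-3-hydroxyhex-4-en-1-yl]-2-[(4-methoxybenzyl)oxy]-5-methylbenzoate
Product: 15 methyl 6-[(E)-6-(tert-butyldimethylsilyloxy)-3-oxohex-4-en-1-yl]-2-[(4-methoxybenzyl)oxy]-5-methylbenzoate
Conditions: Dess–Martin periodinane, CH2Cl2, 0 °C to rt
Reagents that add atoms: none
Why: Dess–Martin oxidation of the secondary allylic alcohol to the (E)-enone under near-neutral conditions.

Step 8
Reactants: 15 methyl 6-[(E)-6-(tert-butyldimethylsilyloxy)-3-oxohex-4-en-1-yl]-2-[(4-methoxybenzyl)oxy]-5-methylbenzoate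
Product: 16 methyl 6-(2-{2-[(E)-3-(tert-butyldimethylsilyloxy)prop-1-en-1-yl]-1,3-dioxolan-2-yl}ethyl)-2-[(4-methoxybenzyl)oxy]-5-methylbenzoate
Conditions: TMSOCH2CH2OTMS (3 equiv), TMSOTf (5 mol%), CH2Cl2, −78 to −20 °C; pyridine quench
Reagents that add atoms: 1,2-bis(trimethylsilyloxy)ethane, C[Si](C)(C)OCCO[Si](C)(C)C
Why: Ketalization with the bis-silyl glycol under catalytic TMSOTf at low temperature converts enones into dioxolanes without double-bond migration or conjugate addition, so the E-alkene should stay in place.

Step 9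
Reactants: 16 methyl 6-(2-{2-[(E)-3-(tert-butyldimethylsilyloxy)prop-1-en-1-yl]-1,3-dioxolan-2-yl}ethyl)-2-[(4-methoxybenzyl)oxy]-5-methylbenzoate
Product: 17 methyl 6-(2-{2-[(E)-3-hydroxyprop-1-en-1-yl]-1,3-dioxolan-2-yl}ethyl)-2-[(4-methoxybenzyl)oxy]-5-methylbenzoate
Conditions: TBAF, THF, 0 °C
Reagents that add atoms: none
Why: Fluoride cleaves the primary allylic silyl ether; ketal, PMB ether and methyl ester are inert to TBAF, and acid (which the allylic ketal would not tolerate) is avoided.

Step 10
Reactants: 17 methyl 6-(2-{2-[(E)-3-hydroxyprop-1-en-1-yl]-1,3-dioxolan-2-yl}ethyl)-2-[(4-methoxybenzyl)oxy]-5-methylbenzoate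
Product: 18 methyl 6-(2-{2-[(E)-3-(methoxycarbonyloxy)prop-1-en-1-yl]-1,3-dioxolan-2-yl}ethyl)-2-[(4-methoxybenzyl)oxy]-5-methylbenzoate
Conditions: ClCO2Me, pyridine, CH2Cl2, 0 °C
Reagents that add atoms: methyl chloroformate, COC(=O)Cl
Why: Acylation of the primary allylic alcohol installs the methyl carbonate leaving group for the allylic substitution.

Step 11
Reactants: 18 methyl 6-(2-{2-[(E)-3-(methoxycarbonyloxy)prop-1-en-1-yl]-1,3-dioxolan-2-yl}ethyl)-2-[(4-methoxybenzyl)oxy]-5-methylbenzoate
Product: 19 methyl 2-hydroxy-6-(2-{2-[(E)-3-(methoxycarbonyloxy)prop-1-en-1-yl]-1,3-dioxolan-2-yl}ethyl)-5-methylbenzoate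
Conditions: DDQ (1.5 equiv), CH2Cl2/pH 7 buffer, 0 °C to rt
Reagents that add atoms: none
Why: Oxidative cleavage of the PMB ether by DDQ in buffered wet CH2Cl2 should free the phenol without acid or base, so the allylic ketal and the carbonate survive.

Step 12
Reactants: 19 methyl 2-hydroxy-6-(2-{2-[(E)-3-(methoxycarbonyloxy)prop-1-en-1-yl]-1,3-dioxolan-2-yl}ethyl)-5-methylbenzoate
Product: 20 methyl 8,8-ethylenedioxy-3-oxo-13,14,15,16,17,18-hexanor-ent-labda-1,4,11-trien-19-oate (C10 methyl α, C9 vinyl α and cis to it, C9–H β)
Conditions: [Ir(cod)Cl]2 (4 mol%), BINOL-derived N,N-bis(1-phenylethyl) phosphoramidite (8 mol%), n-PrNH2 (activation, then removed), Li2CO3 (1 equiv), THF (0.01 M), 50 °C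
Reagents that add atoms: none
Why: Proposed new method: the cyclometalated Ir(I)–phosphoramidite ionizes the primary allylic carbonate to an (η3-allyl)Ir(III) complex, the methoxide released with CO2 (buffered by Li2CO3) forms the lithium phenoxide, and its para carbon C10 attacks the substituted allyl terminus C9 on the face opposite iridium. The closest known reactions are the Ir-catalysed intramolecular allylic dearomatization of para-tethered phenols to spirocyclohexadienones and the Ir-catalysed Friedel–Crafts-type closure of meta-tethered phenols at a para C–H; here the para carbon carries a methyl group, so the same six-ring closure cannot rearomatize and should stop at the dienone. Ring B closes 6-exo (C10 onto C9, leaving C11=C12 as the vinyl branch), helped by the gem-dialkoxy group at C8, whereas attack at C12 would need an eight-membered ring. C9 is set by the ligand, which fixes the allyl face bound to iridium, and C10 follows from C9 through the chair-like transition state that keeps C9–H over the ring and the allyl unit outside it, so that vinyl and methyl should end up cis. The step needs C10 rather than C4 attack, C- rather than O-alkylation and intra- rather than intermolecular reaction: the lithium chelate between phenoxide oxygen and the coplanar ester shields C4 and the oxygen, para attack gives the cross-conjugated dienone with the ester still conjugated, the oxygen cannot reach the allyl unit within the molecule, and high dilution suppresses oligomers.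

Step 13
Reactants: 20 methyl 8,8-ethylenedioxy-3-oxo-13,14,15,16,17,18-hexanor-ent-labda-1,4,11-trien-19-oate
Product: 21 methyl 8,8-ethylenedioxy-3-oxo-13,14,15,16,17,18-hexanor-ent-labda-4,11-dien-19-oate (C1–C2 saturated; C9, C10 as in 20)
Conditions: L-Selectride (1.1 equiv), THF, −78 °C; then H2O
Reagents that add atoms: none
Why: Conjugate reduction: the bulky trialkylborohydride should add to C1, the only β-carbon that bears hydrogen, and the resulting enolate resists further hydride, so the tetrasubstituted alkylidene β-keto ester, the vinyl group and the ketal are kept; a dissolving metal is avoided at the dienone stage because its radical anion could expel the allylic C9 radical and rearomatize.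

Step 14
Reactants: 21 methyl 8,8-ethylenedioxy-3-oxo-13,14,15,16,17,18-hexanor-ent-labda-4,11-dien-19-oate
Product: 23 methyl 8,8-ethylenedioxy-3-oxo-13,14,15,16,17-pentanor-ent-labd-11-en-19-oate (5β-H, 4β-methyl, 4α-CO2Me, 9α-vinyl, 10α-methyl), via lithium enolate 22 (not isolated)
Conditions: Li (2.2 equiv), NH3(l)/THF, −78 °C; then MeI, −78 to −33 °C
Reagents that add atoms: iodomethane, CI
Why: Reductive alkylation: two-electron reduction of the 4-carbomethoxy-Δ4-3-ketone and protonation of C5 by ammonia on the face opposite the axial C10 methyl should give the trans-fused β-keto ester enolate, which iodomethane alkylates at C4 anti to the C10 methyl, so the new methyl is β (equatorial) and the ester α (axial, cis to C20); the isolated vinyl group and the ketal are inert to lithium in ammonia.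

Step 15
Reactants: 23 methyl 8,8-ethylenedioxy-3-oxo-13,14,15,16,17-pentanor-ent-labd-11-en-19-oate
Product: 24 8,8-ethylenedioxy-13,14,15,16,17-pentanor-ent-labd-11-ene-3α,19-diol
Conditions: LiAlH4, THF, 0 °C to rt
Reagents that add atoms: none
Why: Hydride reduction of ketone and ester; axial attack on C3 from the β face, away from the axial 4α substituent, should give the equatorial 3α-alcohol.

Step 16
Reactants: 24 8,8-ethylenedioxy-13,14,15,16,17-pentanor-ent-labd-11-ene-3α,19-diol
Product: 25 19-acetoxy-8,8-ethylenedioxy-13,14,15,16,17-pentanor-ent-labd-11-en-3α-ol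
Conditions: Ac2O (1.1 equiv), pyridine, CH2Cl2, −20 to 0 °C
Reagents that add atoms: acetic anhydride, CC(=O)OC(C)=O
Why: Selective acylation of the primary C19 hydroxyl over the secondary C3 hydroxyl, which is flanked by the quaternary C4.

Step 17
Reactants: 25 19-acetoxy-8,8-ethylenedioxy-13,14,15,16,17-pentanor-ent-labd-11-en-3α-ol
Product: 26 19-acetoxy-3α-hydroxy-13,14,15,16,17-pentanor-ent-labd-11-en-8-one
Conditions: PPTS (0.2 equiv), acetone/H2O, 45 °C
Reagents that add atoms: water, O
Why: Acid-catalysed ketal hydrolysis, eased by relief of the 1,3-diaxial contact between a ketal oxygen and the C10 methyl; PPTS is too weak to move the vinyl double bond into conjugation, and C9, now enolizable, should rest in the equatorial-vinyl arrangement that the target needs.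

Step 18
Reactants: 26 19-acetoxy-3α-hydroxy-13,14,15,16,17-pentanor-ent-labd-11-en-8-one
Product: 27 19-acetoxy-13,14,15,16-tetranor-ent-labda-8(17),11-dien-3α-ol
Conditions: Zn, CH2Br2, TiCl4 (preformed reagent, excess), THF/CH2Cl2, 0 °C to rt
Reagents that add atoms: dibromomethane, BrCBr
Why: Takai–Lombardo methylenation with the gem-dizinc/titanium reagent is non-basic, so the α-vinyl ketone should be neither enolized nor isomerized, and the acetate is not attacked (the free hydroxyl only consumes reagent).

Step 19
Reactants: 27 19-acetoxy-13,14,15,16-tetranor-ent-labda-8(17),11-dien-3α-ol; 28 vinylboronic acid pinacol ester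
Product: 29 19-acetoxy-12-(4,4,5,5-tetramethyl-1,3,2-dioxaborolan-2-yl)-13,14,15,16-tetranor-ent-labda-8(17),11E-dien-3α-ol
Conditions: Hoveyda–Grubbs second-generation catalyst (10 mol%), 28 (5 equiv), 1,4-benzoquinone (10 mol%), CH2Cl2, 40 °C
Reagents that add atoms: none
Why: Olefin cross-metathesis: the monosubstituted C11=C12 vinyl group should react while the 1,1-disubstituted C8 methylene does not, vinyl boronates giving the (E)-alkenyl boronate (C12 comes from 28, the old terminal CH2 leaves as ethylene).

Step 20
Reactants: 29 19-acetoxy-12-(4,4,5,5-tetramethyl-1,3,2-dioxaborolan-2-yl)-13,14,15,16-tetranor-ent-labda-8(17),11E-dien-3α-ol; 30 3-bromofuran-2(5H)-one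
Product: 31 19-O-acetyl-14-deoxy-11,12-didehydroandrographolide (CNP0346413.1)
Conditions: Pd(dppf)Cl2 (5 mol%), K3PO4 (2 equiv), THF/H2O, rt
Reagents that add atoms: none
Why: Suzuki–Miyaura coupling of the (E)-alkenyl boronate with the α-bromobutenolide forms C12–C13 with retention of alkene geometry under base mild enough for the acetate and the butenolide; an olefination of a C11 aldehyde with a furanone phosphonate was not chosen because base would deprotonate the butenolide γ-position first.

**Compound list**

1 | methyl acetoacetate | CC(=O)CC(=O)OC | starting material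
2 | (E)-2-methylbut-2-enal (tiglic aldehyde) | C/C=C(\C)C=O | starting material
3 | methyl 5,6-dimethyl-2-oxocyclohex-3-ene-1-carboxylate (diastereomer mixture) | COC(=O)C1C(C)C(C)C=CC1=O | intermediate
4 | methyl 2-hydroxy-5,6-dimethylbenzoate | COC(=O)c1c(O)ccc(C)c1C | intermediate
5 | methyl 2-[(4-methoxybenzyl)oxy]-5,6-dimethylbenzoate | COC(=O)c1c(OCc2ccc(OC)cc2)ccc(C)c1C | intermediate
6 | allyl bromide | C=CCBr | starting material
7 | benzylic lithium of 5 at the 6-methyl group (not isolated) | [Li]Cc1c(C)ccc(OCc2ccc(OC)cc2)c1C(=O)OC | intermediate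
8 | methyl 6-(but-3-en-1-yl)-2-[(4-methoxybenzyl)oxy]-5-methylbenzoate | COC(=O)c1c(OCc2ccc(OC)cc2)ccc(C)c1CCC=C | intermediate
9 | methyl 6-(3,4-dihydroxybutyl)-2-[(4-methoxybenzyl)oxy]-5-methylbenzoate (not isolated) | COC(=O)c1c(OCc2ccc(OC)cc2)ccc(C)c1CCC(O)CO | intermediate
10 | methyl 2-[(4-methoxybenzyl)oxy]-5-methyl-6-(3-oxopropyl)benzoate | COC(=O)c1c(OCc2ccc(OC)cc2)ccc(C)c1CCC=O | intermediate
11 | tert-butyldimethyl(prop-2-yn-1-yloxy)silane | C#CCO[Si](C)(C)C(C)(C)C | starting material
12 | (E)-[3-(tert-butyldimethylsilyloxy)prop-1-en-1-yl]zirconocene chloride (not isolated) | CC(C)(C)[Si](C)(C)OC/C=C/[Zr](Cl)(C1C=CC=C1)C1C=CC=C1 | intermediate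
13 | (E)-[3-(tert-butyldimethylsilyloxy)prop-1-en-1-yl](methyl)zinc (not isolated) | CC(C)(C)[Si](C)(C)OC/C=C/[Zn]C | intermediate
14 | methyl 6-[(E)-6-(tert-butyldimethylsilyloxy)-3-hydroxyhex-4-en-1-yl]-2-[(4-methoxybenzyl)oxy]-5-methylbenzoate (racemic) | COC(=O)c1c(OCc2ccc(OC)cc2)ccc(C)c1CCC(O)/C=C/CO[Si](C)(C)C(C)(C)C | intermediate
15 | methyl 6-[(E)-6-(tert-butyldimethylsilyloxy)-3-oxohex-4-en-1-yl]-2-[(4-methoxybenzyl)oxy]-5-methylbenzoate | COC(=O)c1c(OCc2ccc(OC)cc2)ccc(C)c1CCC(=O)/C=C/CO[Si](C)(C)C(C)(C)C | intermediate
16 | methyl 6-(2-{2-[(E)-3-(tert-butyldimethylsilyloxy)prop-1-en-1-yl]-1,3-dioxolan-2-yl}ethyl)-2-[(4-methoxybenzyl)oxy]-5-methylbenzoate | COC(=O)c1c(OCc2ccc(OC)cc2)ccc(C)c1CCC3(OCCO3)/C=C/CO[Si](C)(C)C(C)(C)C | intermediate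
17 | methyl 6-(2-{2-[(E)-3-hydroxyprop-1-en-1-yl]-1,3-dioxolan-2-yl}ethyl)-2-[(4-methoxybenzyl)oxy]-5-methylbenzoate | COC(=O)c1c(OCc2ccc(OC)cc2)ccc(C)c1CCC3(OCCO3)/C=C/CO | intermediate
18 | methyl 6-(2-{2-[(E)-3-(methoxycarbonyloxy)prop-1-en-1-yl]-1,3-dioxolan-2-yl}ethyl)-2-[(4-methoxybenzyl)oxy]-5-methylbenzoate | COC(=O)c1c(OCc2ccc(OC)cc2)ccc(C)c1CCC3(OCCO3)/C=C/COC(=O)OC | intermediate
19 | methyl 2-hydroxy-6-(2-{2-[(E)-3-(methoxycarbonyloxy)prop-1-en-1-yl]-1,3-dioxolan-2-yl}ethyl)-5-methylbenzoate (key-step precursor) | COC(=O)c1c(O)ccc(C)c1CCC2(OCCO2)/C=C/COC(=O)OC | intermediate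
20 | methyl 8,8-ethylenedioxy-3-oxo-13,14,15,16,17,18-hexanor-ent-labda-1,4,11-trien-19-oate (10α-methyl, 9α-vinyl; key-step product) | O1CCOC12CCC3=C(C(=O)OC)C(=O)C=C[C@@]3(C)[C@@H]2C=C | intermediate
21 | methyl 8,8-ethylenedioxy-3-oxo-13,14,15,16,17,18-hexanor-ent-labda-4,11-dien-19-oate | O1CCOC12CCC3=C(C(=O)OC)C(=O)CC[C@@]3(C)[C@@H]2C=C | intermediate
22 | lithium C3 enolate of the trans-fused β-keto ester (5β-H; not isolated) | O1CCOC12CC[C@@H]3C(C(=O)OC)=C(O[Li])CC[C@@]3(C)[C@@H]2C=C | intermediate
23 | methyl 8,8-ethylenedioxy-3-oxo-13,14,15,16,17-pentanor-ent-labd-11-en-19-oate (5β-H, 4β-methyl, 4α-ester) | O1CCOC12CC[C@@H]3[C@](C)(C(=O)OC)C(=O)CC[C@@]3(C)[C@@H]2C=C | intermediate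
24 | 8,8-ethylenedioxy-13,14,15,16,17-pentanor-ent-labd-11-ene-3α,19-diol | O1CCOC12CC[C@@H]3[C@](C)(CO)[C@H](O)CC[C@@]3(C)[C@@H]2C=C | intermediate
25 | 19-acetoxy-8,8-ethylenedioxy-13,14,15,16,17-pentanor-ent-labd-11-en-3α-ol | O1CCOC12CC[C@@H]3[C@](C)(COC(C)=O)[C@H](O)CC[C@@]3(C)[C@@H]2C=C | intermediate
26 | 19-acetoxy-3α-hydroxy-13,14,15,16,17-pentanor-ent-labd-11-en-8-one | O=C1CC[C@@H]2[C@](C)(COC(C)=O)[C@H](O)CC[C@@]2(C)[C@@H]1C=C | intermediate
27 | 19-acetoxy-13,14,15,16-tetranor-ent-labda-8(17),11-dien-3α-ol | C=C1CC[C@@H]2[C@](C)(COC(C)=O)[C@H](O)CC[C@@]2(C)[C@@H]1C=C | intermediate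
28 | vinylboronic acid pinacol ester | C=CB1OC(C)(C)C(C)(C)O1 | starting material
29 | 19-acetoxy-12-(pinacolboryl)-13,14,15,16-tetranor-ent-labda-8(17),11E-dien-3α-ol | C=C1CC[C@@H]2[C@](C)(COC(C)=O)[C@H](O)CC[C@@]2(C)[C@@H]1/C=C/B1OC(C)(C)C(C)(C)O1 | intermediate
30 | 3-bromofuran-2(5H)-one | BrC1=CCOC1=O | starting material
31 | 19-O-acetyl-14-deoxy-11,12-didehydroandrographolide (CNP0346413.1) | C=C1CC[C@@H]2[C@](C)(COC(C)=O)[C@H](O)CC[C@@]2(C)[C@@H]1/C=C/C1=CCOC1=O | target

**Step count and risks**

Total step count: 20. Longest linear sequence: 20 steps (1 and 2 to 31); 6, 11, 28 and 30 are taken as catalogue compounds.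

Steps most likely to fail:

1. Step 12 (new method). What may go wrong: bond formation at C9, which is flanked by the C8 ketal and must meet a fully substituted arene carbon, may be slower than intermolecular O- or C-allylation through C12; closure may go through C4 instead of C10; facial control at C10 may be poor; on heating, a [3,3] shift of 20 towards the C4-bonded eight-membered isomer may set in. A wrong C9 epimer alone is tolerable: C9 becomes enolizable in 26 and can be equilibrated there with mild base to the equatorial-vinyl epimer, the ligand antipode then being the one that gives the required C10 configuration. Fallback (known chemistry, no dearomatization): ring A is annulated onto a ring-B ketone. It sets out from methyl acetoacetate 1, whose dianion (NaH, n-BuLi) is hydroxymethylated with formaldehyde to methyl 5-hydroxy-3-oxopentanoate F1 and dehydrated (MsCl, Et3N) to methyl 3-oxopent-4-enoate F2 (Nazarov reagent). The partner, trans-7-methyl-6-vinyl-1,4-dioxaspiro[4.5]decan-8-one F3, comes from commercial 1,4-dioxaspiro[4.5]dec-6-en-8-one by conjugate addition of a vinyl cuprate and trapping of the enolate with iodomethane. Robinson annulation of F3 with F2 through the more substituted enolate (cat. NaOMe; Michael addition anti to the vinyl group, aldol condensation, dehydration) gives enone ester 21, where the route is rejoined. As described this sequence is racemic, so 21 is resolved by chromatography on a chiral stationary phase, or the cuprate step is run with a chiral copper catalyst.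

2. Step 13. What may go wrong: hydride delivery to the doubly activated C5 or to the C3 carbonyl instead of C1. Fallback: C1=C2 is masked as a thiol adduct and the dissolving-metal step does the rest. It sets out from 20: thiophenol with catalytic Et3N (reversible thia-Michael addition, so the adduct at the unhindered C1 should accumulate) gives the 1-phenylthio enone ester F4. Excess lithium in ammonia then reduces C4=C5 and cleaves the C1–S bond, and iodomethane methylates C4, which returns to the route at 23 (steps 13 and 14 merge).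

3. Step 19. What may go wrong: slow metathesis at the vinyl group, which sits between the quaternary C10 and C8, and ruthenium-hydride migration of the skipped 8(17),11-diene into conjugation. Fallback: Mizoroki–Heck vinylation of 27 with 30 (Pd(OAc)2, P(o-tol)3, Ag2CO3, DMF, 80 °C), in which β-hydride elimination towards C12 gives the conjugated (E)-diene; it sets out from 27 and returns directly at 31, with no new compound (F0).

Further compounds
F1 | step 12 | methyl 5-hydroxy-3-oxopentanoate | COC(=O)CC(=O)CCO
F2 | step 12 | methyl 3-oxopent-4-enoate (Nazarov reagent) | COC(=O)CC(=O)C=C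
F3 | step 12 | trans-7-methyl-6-vinyl-1,4-dioxaspiro[4.5]decan-8-one (racemic; the enantiomer leading to 21 is drawn) | O1CCOC12CCC(=O)[C@@H](C)[C@@H]2C=C
F4 | step 13 | methyl 8,8-ethylenedioxy-3-oxo-1-(phenylthio)-13,14,15,16,17,18-hexanor-ent-labda-4,11-dien-19-oate (C1 epimers) | O1CCOC12CCC3=C(C(=O)OC)C(=O)CC(Sc4ccccc4)[C@@]3(C)[C@@H]2C=C
F0 | step 19 | none | none
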